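**Assumption:** the SMILES corresponds to (2R,3S)-2-(4-hydroxy-3,5-dimethoxybenzyl)-4-(4-hydroxy-3-methoxyphenyl)-3-methylbutyl acetate. In lignan numbering this is C8 = S (bears CH3) and C8′ = R (bears CH2OAc), with the two substituents anti in the C7–C7′ zigzag.

## Retrosynthetic overview
1. Target (26) ⇐ lipase-selective O-acetylation of triol 24. Triol 24 ⇐ triple Cu-catalysed Br→OMe exchange on tribromide 22. The aryl oxygens are carried as C–Br until this point.
2. Tribromide 22 ⇐ LiBH4 removal of the (R)-oxazolidinone from 21. Imide 21 ⇐ Evans Z-enolate benzylation of 15 with benzyl bromide 20, which sets C8′ (R).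
3. **Key step:** imide 15 ⇐ MgBr2-templated radical conjugate addition of Me• to the (E)-4-aryl-but-2-enoyl imide 13, which sets C8 (S). The radical-derived CH3 and the later benzyl group add to the same face, which gives the required anti relationship.
4. Enoyl imide 13 ⇐ cross-metathesis of allylarene 7 with acryloyl imide 12. No carbocycle is built. The only ring made is the oxazolidinone auxiliary (step 4), which is recovered in step 12.

## Route

**Step 1**
Reactants: 1 (4-iodophenol), 2 (NBS)
Product: 3 (2-bromo-4-iodophenol)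
Conditions: NBS (1.0 equiv), iPr2NH (cat.), CH2Cl2, 0 °C → rt
Reagents that add atoms: NBS, O=C1CCC(=O)N1Br
Why: Electrophilic aromatic bromination goes ortho to OH because the para position is blocked by iodine.

**Step 2**
Reactants: 3, 4 (potassium allyltrifluoroborate)
Product: 5 (4-allyl-2-bromophenol)
Conditions: Pd(dppf)Cl2 (5 mol%), Cs2CO3, THF/H2O, 70 °C
Reagents that add atoms: C=CC[B-](F)(F)F.[K+]
Why: Suzuki–Miyaura coupling occurs at C–I in preference to the hindered ortho C–Br.

**Step 3**
Reactants: 5, 6 (pivaloyl chloride)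
Product: 7 (4-allyl-2-bromophenyl pivalate)
Conditions: PivCl, Et3N, DMAP (cat.), CH2Cl2, 0 °C
Reagents that add atoms: CC(C)(C)C(=O)Cl
Why: Phenol O-acylation gives a hindered ester that survives the radical, enolate and hydride steps and is removed by methoxide in step 13.

**Step 4**
Reactants: 8 (D-valinol), 9 (diethyl carbonate)
Product: 10 ((R)-4-isopropyloxazolidin-2-one)
Conditions: K2CO3 (cat.), neat, 135 °C, EtOH distilled off
Reagents that add atoms: diethyl carbonate, CCOC(=O)OCC (supplies the ring C=O)
Why: Carbonylative cyclisation of the amino alcohol, with the stereocentre untouched.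

**Step 5**
Reactants: 10, 11 (acryloyl chloride)
Product: 12 ((R)-3-acryloyl-4-isopropyloxazolidin-2-one)
Conditions: n-BuLi, THF, −78 °C; then acryloyl chloride
Reagents that add atoms: C=CC(=O)Cl
Why: N-acylation of the lithiated oxazolidinone.

**Step 6**
Reactants: 7, 12 (3 equiv)
Product: 13 ((R)-3-[(E)-4-(3-bromo-4-pivaloyloxyphenyl)but-2-enoyl]-4-isopropyloxazolidin-2-one)
Conditions: Hoveyda–Grubbs II (5 mol%), p-benzoquinone (10 mol%), CH2Cl2, 40 °C
Reagents that add atoms: none (ethylene is lost)
Why: Cross-metathesis of a type-I allylarene with an excess of the electron-poor acrylimide gives the (E)-enoyl imide selectively.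

**Step 7 (key radical step)**
Reactants: 13, 14 (MeI)
Product: 15 ((R)-3-[(S)-4-(3-bromo-4-pivaloyloxyphenyl)-3-methylbutanoyl]-4-isopropyloxazolidin-2-one)
Conditions: MeI (20 equiv), Bu3SnH (3 equiv, syringe pump), Et3B (1 equiv)/air, MgBr2·OEt2 (2 equiv), CH2Cl2, −78 °C; the major diastereomer is separated by silica chromatography
Reagents that add atoms: MeI, CI
Why: Proposed new method: Bu3Sn• abstracts I from MeI to give Me•. Mg(II) locks the imide in the s-cis chelate, the (R)-iPr group shields one face, and the nucleophilic Me• adds to Cβ on the open face to form C8 (S). The α-imidoyl radical then takes H from Bu3SnH. The closest known reaction is the Lewis-acid-templated Giese addition of iPr•/tBu• to N-enoyl oxazolidinones. Methyl is chosen as the radical because the CH2Ar group then comes from the acceptor, and in step 11 the benzyl group adds to the same face, giving the anti pair.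

**Step 8**
Reactants: 16 (p-cresol), 17 (Br2)
Product: 18 (2,6-dibromo-4-methylphenol)
Conditions: Br2 (2.05 equiv), CH2Cl2, 0 °C
Reagents that add atoms: BrBr
Why: Double ortho SEAr of the para-blocked phenol.

**Step 9**
Reactants: 18, 6
Product: 19 (2,6-dibromo-4-methylphenyl pivalate)
Conditions: NaH, THF, 0 °C; then PivCl
Reagents that add atoms: CC(C)(C)C(=O)Cl
Why: Phenoxide acylation protects the hindered phenol and makes it compatible with NBS and NaHMDS.

**Step 10**
Reactants: 19, 2 (NBS)
Product: 20 (4-(bromomethyl)-2,6-dibromophenyl pivalate)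
Conditions: NBS (1.05 equiv), AIBN (cat.), PhCF3, 85 °C
Reagents that add atoms: NBS, O=C1CCC(=O)N1Br
Why: Wohl–Ziegler radical-chain benzylic bromination, selective for the benzylic C–H over the deactivated ring.

**Step 11**
Reactants: 15, 20 (3 equiv)
Product: 21 ((R)-3-[(2R,3S)-2-(3,5-dibromo-4-pivaloyloxybenzyl)-4-(3-bromo-4-pivaloyloxyphenyl)-3-methylbutanoyl]-4-isopropyloxazolidin-2-one)
Conditions: NaHMDS (1.1 equiv), THF, −78 °C, 45 min; then 20, −78 → −20 °C
Reagents that add atoms: none other than the reactant 20
Why: In this Evans alkylation the Z-sodium chelated enolate is attacked anti to iPr, which is the same face that Me• took in step 7, so C8′ forms as R and the pair is anti.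

**Step 12**
Reactants: 21
Product: 22 ((2R,3S)-2-(3,5-dibromo-4-pivaloyloxybenzyl)-4-(3-bromo-4-pivaloyloxyphenyl)-3-methylbutan-1-ol)
Conditions: LiBH4 (4 equiv), MeOH (1 equiv), THF/Et2O, 0 °C → rt
Reagents that add atoms: none (hydride only; auxiliary 10 is recovered)
Why: Endocyclic-selective hydride cleavage of the imide gives the primary alcohol without touching the α-stereocentre, and a partial loss of the hindered pivalates would be harmless.

**Step 13**
Reactants: 22, 23 (NaOMe)
Product: 24 ((2R,3S)-2-(4-hydroxy-3,5-dimethoxybenzyl)-4-(4-hydroxy-3-methoxyphenyl)-3-methylbutan-1-ol)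
Conditions: CuI (20 mol%), NaOMe (15 equiv), MeOH/DMF, 110 °C, sealed tube
Reagents that add atoms: NaOMe, C[O-].[Na+]
Why: Ullmann-type Cu-catalysed methoxylation of ortho-bromophenoxides (the route used to make syringyl from 2,6-dibromophenols) converts all three ArBr to ArOMe, while methoxide cleaves both pivalates. No stereocentre is epimerisable.

**Step 14**
Reactants: 24, 25 (vinyl acetate)
Product: 26 (target)
Conditions: Novozym 435 (CAL-B), vinyl acetate (5 equiv), TBME, 30 °C
Reagents that add atoms: vinyl acetate, C=COC(C)=O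
Why: Lipase transesterification acetylates only the primary aliphatic alcohol and leaves both phenols free.

## Compound list
1 | 4-iodophenol | Oc1ccc(I)cc1 | starting material
2 | N-bromosuccinimide | O=C1CCC(=O)N1Br | starting material (reagent)
3 | 2-bromo-4-iodophenol | Oc1ccc(I)cc1Br | intermediate
4 | potassium allyltrifluoroborate | C=CC[B-](F)(F)F.[K+] | starting material
5 | 4-allyl-2-bromophenol | C=CCc1ccc(O)c(Br)c1 | intermediate
6 | pivaloyl chloride | CC(C)(C)C(=O)Cl | starting material
7 | 4-allyl-2-bromophenyl pivalate | C=CCc1ccc(OC(=O)C(C)(C)C)c(Br)c1 | intermediate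
8 | D-valinol | CC(C)[C@@H](N)CO | starting material
9 | diethyl carbonate | CCOC(=O)OCC | starting material
10 | (R)-4-isopropyloxazolidin-2-one | CC(C)[C@@H]1COC(=O)N1 | intermediate (auxiliary)
11 | acryloyl chloride | C=CC(=O)Cl | starting material
12 | (R)-3-acryloyl-4-isopropyloxazolidin-2-one | C=CC(=O)N1C(=O)OC[C@H]1C(C)C | intermediate
13 | (R)-3-[(E)-4-(3-bromo-4-pivaloyloxyphenyl)but-2-enoyl]-4-isopropyloxazolidin-2-one | CC(C)(C)C(=O)Oc1ccc(C/C=C/C(=O)N2C(=O)OC[C@H]2C(C)C)cc1Br | intermediate
14 | iodomethane | CI | starting material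
15 | (R)-3-[(S)-4-(3-bromo-4-pivaloyloxyphenyl)-3-methylbutanoyl]-4-isopropyloxazolidin-2-one | CC(C)(C)C(=O)Oc1ccc(C[C@H](C)CC(=O)N2C(=O)OC[C@H]2C(C)C)cc1Br | intermediate
16 | p-cresol | Cc1ccc(O)cc1 | starting material
17 | bromine | BrBr | starting material (reagent)
18 | 2,6-dibromo-4-methylphenol | Cc1cc(Br)c(O)c(Br)c1 | intermediate
19 | 2,6-dibromo-4-methylphenyl pivalate | Cc1cc(Br)c(OC(=O)C(C)(C)C)c(Br)c1 | intermediate
20 | 4-(bromomethyl)-2,6-dibromophenyl pivalate | BrCc1cc(Br)c(OC(=O)C(C)(C)C)c(Br)c1 | intermediate
21 | alkylated imide (2R,3S) | CC(C)(C)C(=O)Oc1ccc(C[C@H](C)[C@H](C(=O)N2C(=O)OC[C@H]2C(C)C)Cc2cc(Br)c(OC(=O)C(C)(C)C)c(Br)c2)cc1Br | intermediate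
22 | (2R,3S)-tribromo alcohol | CC(C)(C)C(=O)Oc1ccc(C[C@H](C)[C@H](CO)Cc2cc(Br)c(OC(=O)C(C)(C)C)c(Br)c2)cc1Br | intermediate
23 | sodium methoxide | C[O-].[Na+] | starting material (reagent)
24 | (2R,3S)-triol | COc1cc(C[C@H](C)[C@H](CO)Cc2cc(OC)c(O)c(OC)c2)ccc1O | intermediate
25 | vinyl acetate | C=COC(C)=O | starting material (reagent)
26 | target acetate | COc1cc(C[C@H](C)[C@H](COC(C)=O)Cc2cc(OC)c(O)c(OC)c2)ccc1O | target

## Totals
Total steps: 14. Longest linear sequence: 9 (1 → 2 → 3 → 6 → 7 → 11 → 12 → 13 → 14, from 4-iodophenol).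

## Three steps most likely to fail
1. **Step 7 (radical methylation).** Et• from Et3B can add instead of Me•, Me• can be quenched by Bu3SnH or solvent, and the diastereoselectivity may be only moderate.
   Fallback: ionic Mg-chelated 1,4-addition of MeMgBr/CuBr·SMe2 to 13 (same face, anti to iPr), which replaces the radical with an organocuprate.
2. **Step 13 (triple Cu-methoxylation).** Hydrodebromination or incomplete exchange of the ortho-bromides next to phenoxides is possible.
   Fallback: install the methoxyls at the fragment stage by methoxylating 5 and 18 with Cu/NaOMe, then run the same sequence with the methoxylated, pivalate-protected fragments.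
3. **Step 6 (cross-metathesis).** The allylarene can isomerise to the propenylarene or homodimerise.
   Fallback: I/Mg exchange on the pivalate of 3, transmetalation to zinc, then Negishi coupling with (E)-4-bromocrotonyl imide (from NBS bromination of crotonyl imide) to give 13 directly.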